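## Retrosynthetic overview
- Goyazensolide ⇐ C15‑O desilylation. The 3(2H)‑furanone is the last ring formed, by transannular 5‑endo‑dig addition of the C10 hydroxyl to C3 of a ten‑membered α'‑hydroxy‑ynone.
- The ten‑membered carbocycle is the second ring, closed at C1–C2 by an intramolecular Nozaki–Hiyama–Kishi reaction (iodoalkyne plus aldehyde). The C2–C3 unit comes from a Sonogashira coupling at the C4 vinyl iodide.
- The C7–C8 bond and the exo‑methylene lactone ⇐ zinc Barbier coupling of a 3‑(bromomethyl)butenolide (C4–C7, C11–C13, C15) with a β‑silyloxy aldehyde (C8–C10, C1, C14). C6 relays to C7 and C8.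
- The butenolide is the first ring, made by RCM of an acrylate ester of a dienol. C6 comes from a lipase resolution of the propargyl alcohol/acrolein adduct, and the Z‑iodoalkene from Red‑Al/I2.
- The aldehyde ⇐ (S)‑2‑methylglycidol from catalytic Sharpless epoxidation of methallyl alcohol (C10), then vinyl‑copper opening and oxidative cleavage.

Assumption: germacrane numbering (C1–C15) is used for advanced intermediates. The given SMILES is read as 6R,7R,8S,10R, with C3 and C6 cis on the C4=C5 bond. CIP labels of unchanged centres switch where substituent priorities change.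

## Route

Step 1
Reactants: 1 2-methylprop-2-en-1-ol (methallyl alcohol)
Product: 2 (S)-2-methylglycidol
Conditions: Ti(OiPr)4 (5 mol %), L-(+)-DIPT (6 mol %), cumene hydroperoxide, 4 Å MS, CH2Cl2, −20 °C
Reagents that add atoms: cumene hydroperoxide CC(C)(OO)c1ccccc1
Why: In this catalytic Sharpless asymmetric epoxidation the Ti/L-(+)-tartrate catalyst delivers oxygen to one face of the achiral allylic alcohol and sets C10 (about 92–95 % ee, with the minor enantiomer leaving later as a separable diastereomer).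

Step 2
Reactants: 2 (S)-2-methylglycidol
Product: 4 (R)-2-[(4-methoxybenzyloxy)methyl]-2-methyloxirane, via sodium alkoxide 3 (not isolated)
Conditions: NaH, then PMBCl, TBAI (cat.), THF, 0 °C → rt
Reagents that add atoms: 4-methoxybenzyl chloride COc1ccc(CCl)cc1
Why: This Williamson etherification of the primary alkoxide leaves the quaternary epoxide carbon untouched (the Payne rearrangement is degenerate here), so only the CIP label changes.

Step 3
Reactants: 4 (R)-2-[(4-methoxybenzyloxy)methyl]-2-methyloxirane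
Product: 5 (R)-1-(4-methoxybenzyloxy)-2-methylpent-4-en-2-ol
Conditions: vinylMgBr, CuI (10 mol %), THF, −40 → 0 °C
Reagents that add atoms: vinylmagnesium bromide C=C[Mg]Br
Why: Copper-catalysed SN2 opening of the 2,2-disubstituted epoxide at its unhindered CH2 forms C8–C9 and frees the C10 tertiary alcohol without touching the stereocentre.

Step 4
Reactants: 5 (R)-1-(4-methoxybenzyloxy)-2-methylpent-4-en-2-ol
Product: 6 (R)-1-(4-methoxybenzyloxy)-2-methyl-2-(triethylsilyloxy)pent-4-ene
Conditions: TESOTf, 2,6-lutidine, CH2Cl2, −78 → 0 °C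
Reagents that add atoms: triethylsilyl triflate CC[Si](CC)(CC)OS(=O)(=O)C(F)(F)F
Why: Silyl triflate silylation reliably caps a hindered tertiary alcohol, and TES is orthogonal to PMB and TBDPS.

Step 5
Reactants: 6 (R)-1-(4-methoxybenzyloxy)-2-methyl-2-(triethylsilyloxy)pent-4-ene
Product: 8 (R)-4-(4-methoxybenzyloxy)-3-methyl-3-(triethylsilyloxy)butanal, via vicinal diol 7 (not isolated)
Conditions: OsO4 (2 mol %), NaIO4, 2,6-lutidine, dioxane/H2O, rt
Reagents that add atoms: osmium tetroxide O=[Os](=O)(=O)=O; sodium periodate [Na+].[O-]I(=O)(=O)=O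
Why: Lemieux–Johnson cleavage (dihydroxylation then glycol fission) of the only alkene gives the C8 aldehyde and spares the ozone-sensitive PMB ring.

Step 6
Reactants: 9 prop-2-yn-1-ol
Product: 10 tert-butyldiphenyl(prop-2-yn-1-yloxy)silane
Conditions: TBDPSCl, imidazole, CH2Cl2, 0 °C → rt
Reagents that add atoms: tert-butyldiphenylsilyl chloride CC(C)(C)[Si](Cl)(c1ccccc1)c1ccccc1
Why: Standard silylation installs an acid-robust group on the future C15 oxygen that lasts until the final step.

Step 7
Reactants: 10 tert-butyldiphenyl(prop-2-yn-1-yloxy)silane; 11 acrolein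
Product: 13 rac-6-(tert-butyldiphenylsilyloxy)hex-1-en-4-yn-3-ol, via lithium acetylide 12 (not isolated)
Conditions: n-BuLi, THF, −78 °C; then acrolein, −78 °C
Reagents that add atoms: none
Why: 1,2-Addition of the hard lithium acetylide to acrolein builds C5–C6 and gives the C6 carbinol as a racemate ready for resolution.

Step 8
Reactants: 13 rac-6-(tert-butyldiphenylsilyloxy)hex-1-en-4-yn-3-ol
Product: 14 (S)-6-(tert-butyldiphenylsilyloxy)hex-1-en-4-yn-3-ol
Conditions: lipase (immobilised Candida antarctica lipase B, EC 3.1.1.3), vinyl acetate, MTBE, 30 °C, stopped at about 53 % conversion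
Reagents that add atoms: none
Why: In this lipase-catalysed kinetic resolution by irreversible transesterification the enzyme acetylates the R enantiomer (Kazlauskas rule, with vinyl in the medium pocket and the long alkynyl arm in the large pocket), so running just past 50 % conversion leaves the S alcohol in ≥99 % ee and fixes C6.

Step 9
Reactants: 14 (S)-6-(tert-butyldiphenylsilyloxy)hex-1-en-4-yn-3-ol
Product: 16 (3S,4Z)-6-(tert-butyldiphenylsilyloxy)-5-iodohexa-1,4-dien-3-ol, via cyclic vinylalanate 15 (not isolated)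
Conditions: Red-Al, THF, 0 °C → rt; then I2, THF, −78 → 0 °C
Reagents that add atoms: iodine II
Why: Hydroxyl-directed trans-hydroalumination places aluminium on C4 inside a five-membered O–Al chelate, and iodinolysis with retention gives the vinyl iodide with iodine cis to C6, which sets the C4=C5 geometry.

Step 10
Reactants: 17 ethyl 2-(hydroxymethyl)acrylate
Product: 18 ethyl 2-[(tert-butyldimethylsilyloxy)methyl]acrylate
Conditions: TBSCl, imidazole, CH2Cl2, 0 °C → rt
Reagents that add atoms: tert-butyldimethylsilyl chloride CC(C)(C)[Si](C)(C)Cl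
Why: Standard silylation masks the future C13 oxygen with a group that can later be removed in the presence of TBDPS.

Step 11
Reactants: 18 ethyl 2-[(tert-butyldimethylsilyloxy)methyl]acrylate
Product: 20 2-[(tert-butyldimethylsilyloxy)methyl]acrylic acid, via lithium carboxylate 19 (not isolated)
Conditions: LiOH, THF/H2O, 0 °C → rt; then cold dilute HCl to pH 4
Reagents that add atoms: lithium hydroxide [Li+].[OH-]
Why: Mild saponification of the unhindered ethyl ester followed by careful acidification gives the acid with the TBS ether intact.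

Step 12
Reactants: 16 (3S,4Z)-6-(tert-butyldiphenylsilyloxy)-5-iodohexa-1,4-dien-3-ol; 20 2-[(tert-butyldimethylsilyloxy)methyl]acrylic acid
Product: 21 (3S,4Z)-6-(tert-butyldiphenylsilyloxy)-5-iodohexa-1,4-dien-3-yl 2-[(tert-butyldimethylsilyloxy)methyl]acrylate
Conditions: DCC, DMAP (cat.), CH2Cl2, 0 °C → rt
Reagents that add atoms: none
Why: Steglich esterification acylates on oxygen, so the C6–O bond and its configuration are retained.

Step 13
Reactants: 21 (3S,4Z)-6-(tert-butyldiphenylsilyloxy)-5-iodohexa-1,4-dien-3-yl 2-[(tert-butyldimethylsilyloxy)methyl]acrylate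
Product: 22 (S)-3-[(tert-butyldimethylsilyloxy)methyl]-5-[(Z)-3-(tert-butyldiphenylsilyloxy)-2-iodoprop-1-enyl]furan-2(5H)-one
Conditions: Hoveyda–Grubbs II (7 mol %), 1,4-benzoquinone (10 mol %), toluene (5 mM), 80 °C
Reagents that add atoms: none
Why: Ring-closing metathesis starts at the terminal vinyl group and closes onto the acrylate to form C7=C11, while the hindered trisubstituted vinyl iodide is inert and the base-free medium protects the acidic C6–H.

Step 14
Reactants: 22 (S)-3-[(tert-butyldimethylsilyloxy)methyl]-5-[(Z)-3-(tert-butyldiphenylsilyloxy)-2-iodoprop-1-enyl]furan-2(5H)-one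
Product: 23 (S)-3-(hydroxymethyl)-5-[(Z)-3-(tert-butyldiphenylsilyloxy)-2-iodoprop-1-enyl]furan-2(5H)-one
Conditions: AcOH/THF/H2O 3:1:1, rt
Reagents that add atoms: none
Why: Acid-catalysed desilylation removes the primary TBS ether far faster than the TBDPS ether and cannot epimerise C6.

Step 15
Reactants: 23 (S)-3-(hydroxymethyl)-5-[(Z)-3-(tert-butyldiphenylsilyloxy)-2-iodoprop-1-enyl]furan-2(5H)-one
Product: 24 (S)-3-(bromomethyl)-5-[(Z)-3-(tert-butyldiphenylsilyloxy)-2-iodoprop-1-enyl]furan-2(5H)-one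
Conditions: CBr4, PPh3, CH2Cl2, 0 °C
Reagents that add atoms: carbon tetrabromide BrC(Br)(Br)Br
Why: The Appel reaction converts the primary allylic alcohol into the bromide under neutral conditions that leave the butenolide stereocentre alone.

Step 16
Reactants: 24 (S)-3-(bromomethyl)-5-[(Z)-3-(tert-butyldiphenylsilyloxy)-2-iodoprop-1-enyl]furan-2(5H)-one; 8 (R)-4-(4-methoxybenzyloxy)-3-methyl-3-(triethylsilyloxy)butanal
Product: 26 (4R,5S)-4-[(1S,3R)-1-hydroxy-4-(4-methoxybenzyloxy)-3-methyl-3-(triethylsilyloxy)butyl]-5-[(Z)-3-(tert-butyldiphenylsilyloxy)-2-iodoprop-1-enyl]-3-methylenedihydrofuran-2(3H)-one, via allylzinc bromide 25 (not isolated)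
Conditions: activated Zn dust, THF/sat. aq NH4Cl, 0 °C → rt
Reagents that add atoms: none
Why: In this zinc Barbier allylation the γ-carbon C7 attacks on the butenolide face anti to the C6 alkenyl group (6,7-trans lactone) through a chair Zimmerman–Traxler transition state whose ring-locked E-type allyl geometry gives the 7,8-anti alcohol, so C7 and C8 are relayed from C6, the exo-methylene is unveiled and the trace C10 epimer is removed by chromatography.

Step 17
Reactants: 26 C8 alcohol from step 16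
Product: 27 8-O-methacryloyl derivative of 26 (6S,7R,8S,10R; all centres spatially unchanged)
Conditions: methacrylic anhydride, Et3N, DMAP (cat.), CH2Cl2, 0 °C → rt
Reagents that add atoms: methacrylic anhydride C=C(C)C(=O)OC(=O)C(C)=C
Why: DMAP-catalysed acylation with retention installs the natural ester early, which also blocks translactonisation and later lactol formation with C1.

Step 18
Reactants: 27 8-O-methacryloyl vinyl iodide
Product: 28 TMS-enyne (27 with C≡C–SiMe3 in place of iodine at C4, alkynyl cis to C6; 6R,7R,8S,10R)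
Conditions: trimethylsilylacetylene, PdCl2(PPh3)2 (5 mol %), CuI (10 mol %), Et3N, THF, rt
Reagents that add atoms: trimethylsilylacetylene C#C[Si](C)(C)C
Why: Sonogashira coupling of the reactive vinyl iodide proceeds at room temperature with retention of olefin geometry, and the tertiary amine base cannot add irreversibly to the acrylate-type acceptors.

Step 19
Reactants: 28 TMS-enyne
Product: 29 primary C1 alcohol (28 without the PMB group)
Conditions: DDQ, CH2Cl2/pH 7 buffer, 0 °C
Reagents that add atoms: none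
Why: Oxidative PMB cleavage is neutral and orthogonal to the TES, TBDPS, TMS-alkyne, ester and lactone groups.

Step 20
Reactants: 29 primary C1 alcohol
Product: 30 iodoalkyne (29 with iodine in place of SiMe3 at C2)
Conditions: NIS, AgNO3 (20 mol %), DMF, rt, dark
Reagents that add atoms: N-iodosuccinimide O=C1CCC(=O)N1I
Why: Silver-catalysed iododesilylation exchanges the alkynyl silane directly for iodine and so avoids the basic or fluoride desilylation that the lactone and TES ether would not tolerate.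

Step 21
Reactants: 30 iodoalkyne alcohol
Product: 31 C1 aldehyde of 30 (α-silyloxy aldehyde without α-hydrogen)
Conditions: DMP, CH2Cl2, 0 °C → rt
Reagents that add atoms: none
Why: Dess–Martin oxidation stops cleanly at the non-enolisable aldehyde under neutral conditions.

Step 22
Reactants: 31 iodoalkyne aldehyde
Product: 33 ten-membered enynol (C1–C2 bond closed; C1-OH as an epimer mixture; 6R,7R,8S,10R), via alkynylchromium(III) species 32 (not isolated)
Conditions: CrCl2 (10 equiv), NiCl2 (cat.), THF/DMF, rt, slow addition, 2 mM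
Reagents that add atoms: none
Why: The intramolecular Nozaki–Hiyama–Kishi reaction generates a non-basic alkynylchromium species that adds only to the aldehyde, the cis C4=C5 olefin pre-folds the chain, and the new C1 stereocentre is irrelevant because it is oxidised next.

Step 23
Reactants: 33 ten-membered enynol
Product: 34 ten-membered ynone (C1 ketone)
Conditions: DMP, CH2Cl2, rt
Reagents that add atoms: none
Why: Dess–Martin oxidation converges both propargylic alcohol epimers to a single ynone.

Step 24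
Reactants: 34 ten-membered ynone
Product: 35 C10 hydroxy-ynone
Conditions: HF·pyridine, pyridine, THF, 0 °C, 1–2 h
Reagents that add atoms: none
Why: Buffered fluoride desilylation removes TES much faster than the primary TBDPS ether and retains C10 because only the O–Si bond breaks.

Step 25
Reactants: 35 C10 hydroxy-ynone
Product: 36 15-O-TBDPS-goyazensolide
Conditions: Ph3PAuNTf2 (5 mol %), toluene, rt
Reagents that add atoms: none
Why: Gold(I) π-acid catalysis triggers a transannular 5-endo-dig oxa-Michael cycloisomerisation of the C10 hydroxyl onto C3, which forms the 3(2H)-furanone, releases alkyne strain and creates no new stereocentre.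

Step 26
Reactants: 36 15-O-TBDPS-goyazensolide
Product: 37 goyazensolide
Conditions: HF·pyridine, THF, 0 °C → rt
Reagents that add atoms: none
Why: Mildly acidic fluoride desilylation frees the C15 alcohol without attacking the methylene lactone, methacrylate or furanone acceptors that basic deprotection would destroy.

## Compound list
1 | 2-methylprop-2-en-1-ol | C=C(C)CO | starting material
2 | (S)-2-methylglycidol | C[C@]1(CO)CO1 | intermediate
3 | sodium (S)-(2-methyloxiran-2-yl)methanolate (not isolated) | C[C@]1(C[O-])CO1.[Na+] | intermediate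
4 | (R)-2-[(4-methoxybenzyloxy)methyl]-2-methyloxirane | C[C@]1(COCc2ccc(OC)cc2)CO1 | intermediate
5 | (R)-1-(4-methoxybenzyloxy)-2-methylpent-4-en-2-ol | C[C@](O)(COCc1ccc(OC)cc1)CC=C | intermediate
6 | (R)-1-(4-methoxybenzyloxy)-2-methyl-2-(triethylsilyloxy)pent-4-ene | C[C@](O[Si](CC)(CC)CC)(COCc1ccc(OC)cc1)CC=C | intermediate
7 | (4R)-5-(4-methoxybenzyloxy)-4-methyl-4-(triethylsilyloxy)pentane-1,2-diol, C2 epimers (not isolated) | C[C@](O[Si](CC)(CC)CC)(COCc1ccc(OC)cc1)CC(O)CO | intermediate
8 | (R)-4-(4-methoxybenzyloxy)-3-methyl-3-(triethylsilyloxy)butanal | C[C@](O[Si](CC)(CC)CC)(COCc1ccc(OC)cc1)CC=O | intermediate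
9 | prop-2-yn-1-ol | C#CCO | starting material
10 | tert-butyldiphenyl(prop-2-yn-1-yloxy)silane | C#CCO[Si](c1ccccc1)(c1ccccc1)C(C)(C)C | intermediate
11 | acrolein | C=CC=O | starting material
12 | [3-(tert-butyldiphenylsilyloxy)prop-1-ynyl]lithium (not isolated) | [Li]C#CCO[Si](c1ccccc1)(c1ccccc1)C(C)(C)C | intermediate
13 | rac-6-(tert-butyldiphenylsilyloxy)hex-1-en-4-yn-3-ol | C=CC(O)C#CCO[Si](c1ccccc1)(c1ccccc1)C(C)(C)C | intermediate
14 | (S)-6-(tert-butyldiphenylsilyloxy)hex-1-en-4-yn-3-ol | C=C[C@H](O)C#CCO[Si](c1ccccc1)(c1ccccc1)C(C)(C)C | intermediate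
15 | sodium bis(2-methoxyethoxy) cyclic vinylalanate, five-membered O–Al–C4=C5–C6 ring (not isolated) | [Na+].C=C[C@@H]1O[Al-](OCCOC)(OCCOC)C(CO[Si](c2ccccc2)(c2ccccc2)C(C)(C)C)=C1 | intermediate
16 | (3S,4Z)-6-(tert-butyldiphenylsilyloxy)-5-iodohexa-1,4-dien-3-ol | C=C[C@H](O)/C=C(\I)CO[Si](c1ccccc1)(c1ccccc1)C(C)(C)C | intermediate
17 | ethyl 2-(hydroxymethyl)acrylate | C=C(CO)C(=O)OCC | starting material
18 | ethyl 2-[(tert-butyldimethylsilyloxy)methyl]acrylate | C=C(CO[Si](C)(C)C(C)(C)C)C(=O)OCC | intermediate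
19 | lithium 2-[(tert-butyldimethylsilyloxy)methyl]acrylate (not isolated) | C=C(CO[Si](C)(C)C(C)(C)C)C(=O)[O-].[Li+] | intermediate
20 | 2-[(tert-butyldimethylsilyloxy)methyl]acrylic acid | C=C(CO[Si](C)(C)C(C)(C)C)C(=O)O | intermediate
21 | (3S,4Z)-6-(tert-butyldiphenylsilyloxy)-5-iodohexa-1,4-dien-3-yl 2-[(tert-butyldimethylsilyloxy)methyl]acrylate | C=C[C@H](OC(=O)C(=C)CO[Si](C)(C)C(C)(C)C)/C=C(\I)CO[Si](c1ccccc1)(c1ccccc1)C(C)(C)C | intermediate
22 | (S)-3-[(tert-butyldimethylsilyloxy)methyl]-5-[(Z)-3-(tert-butyldiphenylsilyloxy)-2-iodoprop-1-enyl]furan-2(5H)-one | O=C1O[C@H](/C=C(\I)CO[Si](c2ccccc2)(c2ccccc2)C(C)(C)C)C=C1CO[Si](C)(C)C(C)(C)C | intermediate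
23 | (S)-3-(hydroxymethyl)-5-[(Z)-3-(tert-butyldiphenylsilyloxy)-2-iodoprop-1-enyl]furan-2(5H)-one | O=C1O[C@H](/C=C(\I)CO[Si](c2ccccc2)(c2ccccc2)C(C)(C)C)C=C1CO | intermediate
24 | (S)-3-(bromomethyl)-5-[(Z)-3-(tert-butyldiphenylsilyloxy)-2-iodoprop-1-enyl]furan-2(5H)-one | O=C1O[C@H](/C=C(\I)CO[Si](c2ccccc2)(c2ccccc2)C(C)(C)C)C=C1CBr | intermediate
25 | allylzinc bromide derived from 24 (not isolated) | O=C1O[C@H](/C=C(\I)CO[Si](c2ccccc2)(c2ccccc2)C(C)(C)C)C=C1C[Zn]Br | intermediate
26 | Barbier product, C8 alcohol with 6,7-trans α-methylene lactone (6S,7R,8S,10R) | C=C1C(=O)O[C@H](/C=C(\I)CO[Si](c2ccccc2)(c2ccccc2)C(C)(C)C)[C@H]1[C@@H](O)C[C@@](C)(O[Si](CC)(CC)CC)COCc1ccc(OC)cc1 | intermediate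
27 | 8-O-methacryloyl derivative of 26 | C=C1C(=O)O[C@H](/C=C(\I)CO[Si](c2ccccc2)(c2ccccc2)C(C)(C)C)[C@H]1[C@@H](OC(=O)C(C)=C)C[C@@](C)(O[Si](CC)(CC)CC)COCc1ccc(OC)cc1 | intermediate
28 | TMS-enyne (C≡C–SiMe3 at C4, cis to C6) | C=C1C(=O)O[C@H](/C=C(\C#C[Si](C)(C)C)CO[Si](c2ccccc2)(c2ccccc2)C(C)(C)C)[C@H]1[C@@H](OC(=O)C(C)=C)C[C@@](C)(O[Si](CC)(CC)CC)COCc1ccc(OC)cc1 | intermediate
29 | primary C1 alcohol (PMB removed) | C=C1C(=O)O[C@H](/C=C(\C#C[Si](C)(C)C)CO[Si](c2ccccc2)(c2ccccc2)C(C)(C)C)[C@H]1[C@@H](OC(=O)C(C)=C)C[C@@](C)(O[Si](CC)(CC)CC)CO | intermediate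
30 | iodoalkyne alcohol | C=C1C(=O)O[C@H](/C=C(\C#CI)CO[Si](c2ccccc2)(c2ccccc2)C(C)(C)C)[C@H]1[C@@H](OC(=O)C(C)=C)C[C@@](C)(O[Si](CC)(CC)CC)CO | intermediate
31 | iodoalkyne C1 aldehyde | C=C1C(=O)O[C@H](/C=C(\C#CI)CO[Si](c2ccccc2)(c2ccccc2)C(C)(C)C)[C@H]1[C@@H](OC(=O)C(C)=C)C[C@@](C)(O[Si](CC)(CC)CC)C=O | intermediate
32 | alkynylchromium(III) dichloride derived from 31 (not isolated) | C=C1C(=O)O[C@H](/C=C(\C#C[Cr](Cl)Cl)CO[Si](c2ccccc2)(c2ccccc2)C(C)(C)C)[C@H]1[C@@H](OC(=O)C(C)=C)C[C@@](C)(O[Si](CC)(CC)CC)C=O | intermediate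
33 | ten-membered enynol, C1 epimers | C=C(C)C(=O)O[C@H]1C[C@@](C)(O[Si](CC)(CC)CC)C(O)C#C/C(CO[Si](c3ccccc3)(c3ccccc3)C(C)(C)C)=C\[C@H]2OC(=O)C(=C)[C@H]12 | intermediate
34 | ten-membered ynone | C=C(C)C(=O)O[C@H]1C[C@@](C)(O[Si](CC)(CC)CC)C(=O)C#C/C(CO[Si](c3ccccc3)(c3ccccc3)C(C)(C)C)=C\[C@H]2OC(=O)C(=C)[C@H]12 | intermediate
35 | C10 hydroxy-ynone | C=C(C)C(=O)O[C@H]1C[C@@](C)(O)C(=O)C#C/C(CO[Si](c3ccccc3)(c3ccccc3)C(C)(C)C)=C\[C@H]2OC(=O)C(=C)[C@H]12 | intermediate
36 | 15-O-TBDPS-goyazensolide | C=C(C)C(=O)O[C@H]1C[C@@]2(C)OC(=CC2=O)/C(CO[Si](c3ccccc3)(c3ccccc3)C(C)(C)C)=C\[C@H]2OC(=O)C(=C)[C@H]12 | intermediate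
37 | goyazensolide | C=C(C)C(=O)O[C@H]1C[C@@]2(C)OC(=CC2=O)/C(CO)=C\[C@H]2OC(=O)C(=C)[C@H]12 | target

## Step count and risks
Total steps: 26. Longest linear sequence: 19 (steps 6–9, then 12–26).

**Step 13 (RCM onto a 1,1-disubstituted acrylate beside a vinyl iodide).** The risks are slow closure, catalyst decay and olefin migration. The fallback closes the ring on an unhindered acrylate and brings in C13 afterwards. It sets out from 16.
- Acryloyl chloride and iPr2NEt give the acrylate ester F1.
- Metathesis in refluxing CH2Cl2 gives the unsubstituted butenolide F2.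
- Lithium phenylselenide adds to C7 anti to the C6 substituent, and the enolate is trapped with monomeric formaldehyde at −78 °C. This gives the β-phenylselanyl α-hydroxymethyl lactone F3.
- H2O2 oxidation and syn-elimination, directed away from the oxygen-bearing C6, restore the C7=C11 bond. The route is rejoined at 23.

**Step 16 (Barbier coupling, C7/C8 diastereocontrol).** The risk is that the 7,8-syn alcohol dominates. The fallback corrects C8 by inversion instead of relying on the transition state. It sets out from 24 and 8.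
- Their coupling product of the wrong C8 configuration, the C8 epimer F4, is isolated.
- F4 undergoes Mitsunobu esterification with methacrylic acid (PPh3, DIAD, toluene, 0 °C → rt).
- The SN2 displacement inverts C8 and installs the methacrylate in one operation. The route is rejoined at 27, so 26 and step 17 are bypassed.

**Step 22 (NHK macrocyclisation).** The risks are oligomerisation and protodemetalation of the alkynylchromium species. The fallback closes the ring at C3–C4 instead of C1–C2. It sets out from 27.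
- DDQ gives the vinyl iodide primary alcohol F5.
- Dess–Martin oxidation gives the vinyl iodide aldehyde F6.
- Ethynylmagnesium bromide with CeCl3 at −78 °C adds chemoselectively to the aldehyde and gives the terminal propargylic alcohol F7 (C1 epimers).
- A high-dilution intramolecular Sonogashira coupling (Pd(PPh3)4, CuI, Et3N, THF, slow addition) joins the alkyne terminus to the C4 vinyl iodide. The route is rejoined at 33, so steps 18–22 are bypassed.

Further compounds
F1 | step 13 | (3S,4Z)-6-(tert-butyldiphenylsilyloxy)-5-iodohexa-1,4-dien-3-yl acrylate | C=C[C@H](OC(=O)C=C)/C=C(\I)CO[Si](c1ccccc1)(c1ccccc1)C(C)(C)C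
F2 | step 13 | (S)-5-[(Z)-3-(tert-butyldiphenylsilyloxy)-2-iodoprop-1-enyl]furan-2(5H)-one | O=C1O[C@H](/C=C(\I)CO[Si](c2ccccc2)(c2ccccc2)C(C)(C)C)C=C1
F3 | step 13 | (5R)-3-(hydroxymethyl)-4-(phenylselanyl)-5-[(Z)-3-(tert-butyldiphenylsilyloxy)-2-iodoprop-1-enyl]dihydrofuran-2(3H)-one | O=C1O[C@H](/C=C(\I)CO[Si](c2ccccc2)(c2ccccc2)C(C)(C)C)C([Se]c2ccccc2)C1CO
F4 | step 16 | C8 epimer of 26 (7,8-syn alcohol) | C=C1C(=O)O[C@H](/C=C(\I)CO[Si](c2ccccc2)(c2ccccc2)C(C)(C)C)[C@H]1[C@H](O)C[C@@](C)(O[Si](CC)(CC)CC)COCc1ccc(OC)cc1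
F5 | step 22 | vinyl iodide primary C1 alcohol (27 without PMB) | C=C1C(=O)O[C@H](/C=C(\I)CO[Si](c2ccccc2)(c2ccccc2)C(C)(C)C)[C@H]1[C@@H](OC(=O)C(C)=C)C[C@@](C)(O[Si](CC)(CC)CC)CO
F6 | step 22 | vinyl iodide C1 aldehyde | C=C1C(=O)O[C@H](/C=C(\I)CO[Si](c2ccccc2)(c2ccccc2)C(C)(C)C)[C@H]1[C@@H](OC(=O)C(C)=C)C[C@@](C)(O[Si](CC)(CC)CC)C=O
F7 | step 22 | vinyl iodide terminal propargylic alcohol, C1 epimers | C=C1C(=O)O[C@H](/C=C(\I)CO[Si](c2ccccc2)(c2ccccc2)C(C)(C)C)[C@H]1[C@@H](OC(=O)C(C)=C)C[C@@](C)(O[Si](CC)(CC)CC)C(O)C#C
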